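Ring C is disconnected across C3–C4 and O1–C2. This reveals the O1–C8a–C4a–C4 unit of rings A and C as the oxa-diene of an ortho-quinone methide, and C2–C3 with ring B as a styrene. In the key step the phenolic aldehyde 5 is turned in the flask, via its dimethyl acetal, into an α-methoxy ortho-quinone methide. A chiral Brønsted acid guides it through an inverse-demand oxa-Diels–Alder reaction with the catechol-protected styrene 9; both bonds and the C2 stereocentre form at once, with C4 at the alcohol level. Both prenyl groups are installed on ring A first; oxidation at C4 and desilylation finish the synthesis.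

Key step: step 5

Remark: the target is the (2S) enantiomer, with C2 as its only stereocentre. The sense of induction of the chiral acid in step 5 is assigned by analogy; the catalyst antipode is taken if a first run shows the opposite sense.

Step 1
Reactants: 1 2,4,6-trihydroxybenzaldehyde; 2 prenyl bromide (1-bromo-3-methylbut-2-ene)
Product: 3 2,4,6-trihydroxy-3,5-bis(3-methylbut-2-en-1-yl)benzaldehyde
Conditions: 2 (2.1 equiv), KOH (3 equiv), H2O, 0 °C to rt
Reagents that add atoms: prenyl bromide (2), CC(C)=CCBr
Why: Double C-alkylation of the ambident phloroglucinolate at its two free ring carbons (SN2 at the primary allylic bromide), the protic medium disfavouring O-alkylation, as in the prenylation of acylphloroglucinols.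

Step 2
Reactants: 3 2,4,6-trihydroxy-3,5-bis(3-methylbut-2-en-1-yl)benzaldehyde; 4 tert-butyldimethylsilyl chloride
Product: 5 4,6-bis(tert-butyldimethylsilyloxy)-2-hydroxy-3,5-bis(3-methylbut-2-en-1-yl)benzaldehyde
Conditions: 4 (2.2 equiv), imidazole (3 equiv), DMF, 0 °C to rt
Reagents that add atoms: tert-butyldimethylsilyl chloride (4), CC(C)(C)[Si](C)(C)Cl
Why: Silyl ether formation at the para hydroxyl and at one of the two homotopic ortho hydroxyls, the last ortho hydroxyl being deactivated by its hydrogen bond to the formyl group, which leaves exactly one phenol for the key step.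

Step 3
Reactants: 6 3,4-dihydroxybenzaldehyde; 4 tert-butyldimethylsilyl chloride
Product: 7 3,4-bis(tert-butyldimethylsilyloxy)benzaldehyde
Conditions: 4 (2.4 equiv), imidazole (3 equiv), DMF, rt
Reagents that add atoms: tert-butyldimethylsilyl chloride (4), CC(C)(C)[Si](C)(C)Cl
Why: Standard bis-silylation of the catechol gives acid-stable, moderately electron-releasing ethers that survive the key step and fall in the final fluoride step.

Step 4
Reactants: 7 3,4-bis(tert-butyldimethylsilyloxy)benzaldehyde; 8 methyltriphenylphosphonium bromide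
Product: 9 3,4-bis(tert-butyldimethylsilyloxy)styrene
Conditions: 8 (1.3 equiv), n-BuLi (1.25 equiv), THF, 0 °C; then 7, 0 °C to rt
Reagents that add atoms: methyltriphenylphosphonium bromide (8), C[P+](c1ccccc1)(c1ccccc1)c1ccccc1.[Br-]
Why: Wittig methylenation of the aryl aldehyde with the non-stabilised ylide made in the flask gives the terminal styrene, with no stereochemical issue.

Step 5
Reactants: 5 4,6-bis(tert-butyldimethylsilyloxy)-2-hydroxy-3,5-bis(3-methylbut-2-en-1-yl)benzaldehyde; 9 3,4-bis(tert-butyldimethylsilyloxy)styrene; 10 trimethyl orthoformate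
Product: 14 (2S)-2-[3,4-bis(tert-butyldimethylsilyloxy)phenyl]-5,7-bis(tert-butyldimethylsilyloxy)-6,8-bis(3-methylbut-2-en-1-yl)chroman-4-ol as C4 epimers, via dimethyl acetal 11 (not isolated), via ortho-quinone methide 12 (not isolated), via 4-methoxyflavan 13 (not isolated)
Conditions: 5, 10 (1.5 equiv), (R)-3,3'-bis(2,4,6-triisopropylphenyl)-1,1'-binaphthyl-2,2'-diyl N-triflylphosphoramide (5 mol %), toluene, rt; then 9 (1.5 equiv), −40 °C; then THF–H2O (4:1), p-TsOH·H2O (10 mol %), 0 °C to rt
Reagents that add atoms: water, O (the C4 hydroxyl oxygen of 14); trimethyl orthoformate (10), COC(OC)OC (its methoxy group is carried only by 11, 12 and 13)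
Why: Acid-catalysed acetalisation of 5 with 10 gives 11, which loses methanol to the α-methoxy ortho-quinone methide 12 held as a hydrogen-bonded ion pair by the chiral phosphoramide, and its C=C–C=O oxa-diene (C4, C4a, C8a, O1 of the target) adds the electron-rich styrene 9 in an inverse-electron-demand oxa-Diels–Alder reaction in which the nucleophilic CH2 of 9 bonds to C4 and the quinone methide oxygen to the benzylic carbon C2, ring A regaining aromaticity. The closest known reactions are the acid-catalysed three-component coupling of salicylaldehydes, orthoformates and styrenes to 4-alkoxyflavans and the chiral Brønsted-acid-catalysed [4+2] cycloadditions of ortho-quinone methides formed in the flask with styrenes. Ring C closes as a six-membered ring by a concerted but asynchronous [4+2] cycloaddition (C–C bond formation leading, then capture of the developing benzylic cation by oxygen). C2 is set by the chiral phosphoramide anion bound at the quinone methide oxygen, which blocks one face so that 9 adds endo to the open face of E-configured 12 and should give mainly cis-13 (2S,4S); C4 is then scrambled by the SN1 hydrolysis to 14 and erased in step 6, so only the configuration at C2 matters. The step needs regioselectivity (given by the polarity of the styrene), chemoselectivity for the styrene over the prenyl double bonds and silyl ethers (given by the higher nucleophilicity and excess of 9 and by a moderately strong acid at low temperature) and face selectivity at C2 (given by the catalyst). Only one phenol is free in 5 and O5 stays silylated in 13, so neither a regioisomeric nor a second quinone methide can form.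

Step 6
Reactants: 14 (2S)-2-[3,4-bis(tert-butyldimethylsilyloxy)phenyl]-5,7-bis(tert-butyldimethylsilyloxy)-6,8-bis(3-methylbut-2-en-1-yl)chroman-4-ol as C4 epimers
Product: 15 (2S)-2-[3,4-bis(tert-butyldimethylsilyloxy)phenyl]-5,7-bis(tert-butyldimethylsilyloxy)-6,8-bis(3-methylbut-2-en-1-yl)chroman-4-one
Conditions: Dess–Martin periodinane (1.5 equiv), NaHCO3 (5 equiv), CH2Cl2, 0 °C to rt
Reagents that add atoms: none
Why: Dess–Martin oxidation of the secondary benzylic alcohol converges both C4 epimers to the ketone under buffered conditions that should leave the silyl ethers, the prenyl alkenes and the C2 stereocentre untouched.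

Step 7
Reactants: 15 (2S)-2-[3,4-bis(tert-butyldimethylsilyloxy)phenyl]-5,7-bis(tert-butyldimethylsilyloxy)-6,8-bis(3-methylbut-2-en-1-yl)chroman-4-one
Product: 16 6,8-diprenyleriodictyol, (2S)-2-(3,4-dihydroxyphenyl)-5,7-dihydroxy-6,8-bis(3-methylbut-2-en-1-yl)chroman-4-one
Conditions: TBAF (4.4 equiv), AcOH (4.4 equiv), THF, 0 °C
Reagents that add atoms: none
Why: Fluoride-mediated cleavage of the four aryl silyl ethers, buffered with acetic acid so that neither phenoxide-triggered ring opening to the chalcone (loss of C2 configuration) nor acid-triggered cyclisation of the ortho-prenyl phenols should occur.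

Compound list

1 | 2,4,6-trihydroxybenzaldehyde | O=Cc1c(O)cc(O)cc1O | starting material
2 | prenyl bromide (1-bromo-3-methylbut-2-ene) | CC(C)=CCBr | starting material
3 | 2,4,6-trihydroxy-3,5-bis(3-methylbut-2-en-1-yl)benzaldehyde | CC(C)=CCc1c(O)c(CC=C(C)C)c(O)c(C=O)c1O | intermediate
4 | tert-butyldimethylsilyl chloride | CC(C)(C)[Si](C)(C)Cl | starting material
5 | 4,6-bis(tert-butyldimethylsilyloxy)-2-hydroxy-3,5-bis(3-methylbut-2-en-1-yl)benzaldehyde | CC(C)=CCc1c(O[Si](C)(C)C(C)(C)C)c(CC=C(C)C)c(O)c(C=O)c1O[Si](C)(C)C(C)(C)C | intermediate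
6 | 3,4-dihydroxybenzaldehyde | O=Cc1ccc(O)c(O)c1 | starting material
7 | 3,4-bis(tert-butyldimethylsilyloxy)benzaldehyde | O=Cc1ccc(O[Si](C)(C)C(C)(C)C)c(O[Si](C)(C)C(C)(C)C)c1 | intermediate
8 | methyltriphenylphosphonium bromide | C[P+](c1ccccc1)(c1ccccc1)c1ccccc1.[Br-] | starting material
9 | 3,4-bis(tert-butyldimethylsilyloxy)styrene | C=Cc1ccc(O[Si](C)(C)C(C)(C)C)c(O[Si](C)(C)C(C)(C)C)c1 | intermediate
10 | trimethyl orthoformate | COC(OC)OC | starting material
11 | dimethyl acetal of 5: 3,5-bis(tert-butyldimethylsilyloxy)-2-(dimethoxymethyl)-4,6-bis(3-methylbut-2-en-1-yl)phenol | COC(OC)c1c(O)c(CC=C(C)C)c(O[Si](C)(C)C(C)(C)C)c(CC=C(C)C)c1O[Si](C)(C)C(C)(C)C | intermediate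
12 | (6E)-3,5-bis(tert-butyldimethylsilyloxy)-6-(methoxymethylidene)-2,4-bis(3-methylbut-2-en-1-yl)cyclohexa-2,4-dien-1-one (α-methoxy ortho-quinone methide, methoxy group anti to the ring carbonyl) | CO/C=C1/C(=O)C(CC=C(C)C)=C(O[Si](C)(C)C(C)(C)C)C(CC=C(C)C)=C1O[Si](C)(C)C(C)(C)C | intermediate
13 | (2S,4S)-2-[3,4-bis(tert-butyldimethylsilyloxy)phenyl]-5,7-bis(tert-butyldimethylsilyloxy)-4-methoxy-6,8-bis(3-methylbut-2-en-1-yl)chromane (2,4-cis) | CC(C)=CCc1c(O[Si](C)(C)C(C)(C)C)c(CC=C(C)C)c2c(c1O[Si](C)(C)C(C)(C)C)[C@@H](OC)C[C@@H](c1ccc(O[Si](C)(C)C(C)(C)C)c(O[Si](C)(C)C(C)(C)C)c1)O2 | intermediate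
14 | (2S)-2-[3,4-bis(tert-butyldimethylsilyloxy)phenyl]-5,7-bis(tert-butyldimethylsilyloxy)-6,8-bis(3-methylbut-2-en-1-yl)chroman-4-ol (mixture of C4 epimers, C4 left undefined) | CC(C)=CCc1c(O[Si](C)(C)C(C)(C)C)c(CC=C(C)C)c2c(c1O[Si](C)(C)C(C)(C)C)C(O)C[C@@H](c1ccc(O[Si](C)(C)C(C)(C)C)c(O[Si](C)(C)C(C)(C)C)c1)O2 | intermediate
15 | (2S)-2-[3,4-bis(tert-butyldimethylsilyloxy)phenyl]-5,7-bis(tert-butyldimethylsilyloxy)-6,8-bis(3-methylbut-2-en-1-yl)chroman-4-one | CC(C)=CCc1c(O[Si](C)(C)C(C)(C)C)c(CC=C(C)C)c2c(c1O[Si](C)(C)C(C)(C)C)C(=O)C[C@@H](c1ccc(O[Si](C)(C)C(C)(C)C)c(O[Si](C)(C)C(C)(C)C)c1)O2 | intermediate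
16 | 6,8-diprenyleriodictyol, (2S)-2-(3,4-dihydroxyphenyl)-5,7-dihydroxy-6,8-bis(3-methylbut-2-en-1-yl)chroman-4-one | CC(C)=CCc1c(O)c(CC=C(C)C)c2c(c1O)C(=O)C[C@@H](c1ccc(O)c(O)c1)O2 | target

Total step count: 7. Longest linear sequence: 5 steps (steps 1, 2, 5, 6, 7).

Steps most likely to fail

Step 5. Face discrimination at C2 may be insufficient, because the stereocentre forms at the carbon remote from the catalyst-bound oxygen and any exo or stepwise pathway erodes it. C2 may also erode by reversible ionisation of the benzylic O1–C2 bond under the acid. The fallback replaces catalyst control by resolution. Setting out from 5, 9 and 10, the same cycloaddition is run with the achiral Lewis acid Sc(OTf)3 (10 mol %, CH2Cl2, 0 °C), which should give racemic cis-4-methoxyflavan F1. Hydrolysis in the flask as in step 5 should give racemic flavan-4-ol F2, and Dess–Martin oxidation as in step 6 should give racemic tetrasilyl flavanone F3. F3 is resolved by preparative HPLC on an amylose tris(3,5-dimethylphenylcarbamate) phase. The (2S) enantiomer is 15, where the route is rejoined before step 7; the (2R) flavanone F4 is set aside.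

Step 1. Over-alkylation to geminally diprenylated, dearomatised products and O-prenylation compete with the double C-alkylation of the phloroglucinolate. The fallback sets out from 1 and uses Friedel–Crafts prenylation with 2-methylbut-3-en-2-ol and BF3·OEt2 in dioxane at rt. This is an electrophilic substitution of the neutral phenol by the dimethylallyl cation instead of an alkylation of the phenolate, and it leads directly back to 3.

Step 6. The very electron-rich benzylic alcohol may ionise at C4 under the acetic acid released (dehydration to the flav-3-ene), and ligand exchange at the carbinol flanked by the silyl ether may be slow. The fallback sets out from 13, isolated by quenching step 5 with Et3N before the aqueous acid stage. DDQ (1.2 equiv) in CH2Cl2–pH 7 buffer at 0 °C abstracts the C4 hydride, water adds to the O-methyl oxocarbenium ion and the hemiketal loses methanol, which should give 15 directly.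

Further compounds

F1 | step 5 | racemic cis-2-[3,4-bis(tert-butyldimethylsilyloxy)phenyl]-5,7-bis(tert-butyldimethylsilyloxy)-4-methoxy-6,8-bis(3-methylbut-2-en-1-yl)chromane | CC(C)=CCc1c(O[Si](C)(C)C(C)(C)C)c(CC=C(C)C)c2c(c1O[Si](C)(C)C(C)(C)C)C(OC)CC(c1ccc(O[Si](C)(C)C(C)(C)C)c(O[Si](C)(C)C(C)(C)C)c1)O2
F2 | step 5 | racemic 2-[3,4-bis(tert-butyldimethylsilyloxy)phenyl]-5,7-bis(tert-butyldimethylsilyloxy)-6,8-bis(3-methylbut-2-en-1-yl)chroman-4-ol (C4 epimers) | CC(C)=CCc1c(O[Si](C)(C)C(C)(C)C)c(CC=C(C)C)c2c(c1O[Si](C)(C)C(C)(C)C)C(O)CC(c1ccc(O[Si](C)(C)C(C)(C)C)c(O[Si](C)(C)C(C)(C)C)c1)O2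
F3 | step 5 | racemic 2-[3,4-bis(tert-butyldimethylsilyloxy)phenyl]-5,7-bis(tert-butyldimethylsilyloxy)-6,8-bis(3-methylbut-2-en-1-yl)chroman-4-one | CC(C)=CCc1c(O[Si](C)(C)C(C)(C)C)c(CC=C(C)C)c2c(c1O[Si](C)(C)C(C)(C)C)C(=O)CC(c1ccc(O[Si](C)(C)C(C)(C)C)c(O[Si](C)(C)C(C)(C)C)c1)O2
F4 | step 5 | (2R)-2-[3,4-bis(tert-butyldimethylsilyloxy)phenyl]-5,7-bis(tert-butyldimethylsilyloxy)-6,8-bis(3-methylbut-2-en-1-yl)chroman-4-one | CC(C)=CCc1c(O[Si](C)(C)C(C)(C)C)c(CC=C(C)C)c2c(c1O[Si](C)(C)C(C)(C)C)C(=O)C[C@H](c1ccc(O[Si](C)(C)C(C)(C)C)c(O[Si](C)(C)C(C)(C)C)c1)O2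
F0 | step 1 | none | none
F0 | step 6 | none | none
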